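## Retrosynthetic overview

1. The target comes from a transannular aldol addition. It forms the C1–C5 bond and closes the five- and seven-membered rings together, starting from a ten-membered 3-hydroxy-1,6-dione (a 5,10-seco-halimane).
2. The ten-membered dione comes from ozonolysis of the tetrasubstituted C5=C10 alkene of an octalin. The C3 carbinol comes from CBS reduction of a C3 ketone.
3. The C5=C10 octalin comes from alkene migration in a C5=C6 octalin. The side chain comes from methylenation of a C9 aldehyde, then hydroboration and B-alkyl Suzuki coupling with 4-bromobutenolide.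
4. The C5=C6 octalin comes from an organocatalytic enantioselective Diels–Alder reaction of tiglaldehyde with 2,2-dimethyl-3-vinylcyclohex-3-en-1-one, which sets C8 and C9. The diene comes from 2,2-dimethylcyclohexane-1,3-dione.
5. Ring order: ring A (bought), ring B (Diels–Alder), butenolide (bought ring, attached), ten-membered ring (cleavage), then five- and seven-membered rings (aldol).

Locants follow halimane numbering. Ring A is C1–C5 and C10, ring B is C5–C10. C4 carries the gem-dimethyl group, C8 a methyl, and C9 a methyl plus the chain C11–C16. In the target, C1 is the ring-fusion CH, C5 the ring-fusion carbinol and C10 the ketone.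

The route is written for the enantiomer of the IDPi catalyst that covers the C-alpha-Si face of 5.

Assumption: 6 is drawn as the endo adduct (10R). Any 10-epimer is carried along, because C10 becomes sp2 in step 6.

## Route

Step 1
Reactants: 1 2,2-dimethylcyclohexane-1,3-dione
Product: 3 6,6-dimethyl-5-oxocyclohex-1-en-1-yl trifluoromethanesulfonate, via lithium enolate 2 (not isolated)
Conditions: LiN(SiMe3)2 (1.05 equiv), THF, −78 °C; PhNTf2 (1.1 equiv), −78 → 0 °C
Reagents that add atoms: N-phenylbis(trifluoromethanesulfonimide), FC(F)(F)S(=O)(=O)N(c1ccccc1)S(=O)(=O)C(F)(F)F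
Why: Enol triflate formation: the two alpha-CH2 groups are equivalent and the quaternary carbon blocks any other enolate, so kinetic deprotonation and O-triflation give one product, and no stereocentre is formed.

Step 2
Reactants: 3 6,6-dimethyl-5-oxocyclohex-1-en-1-yl trifluoromethanesulfonate
Product: 4 2,2-dimethyl-3-vinylcyclohex-3-en-1-one
Conditions: CH2=CHSnBu3 (1.1 equiv), Pd(PPh3)4 (3 mol %), LiCl (3 equiv), THF, 65 °C
Reagents that add atoms: tributyl(vinyl)stannane, C=C[Sn](CCCC)(CCCC)CCCC
Why: Stille coupling: zerovalent palladium adds oxidatively into the vinyl C–OTf bond with chloride assistance, vinyl is transferred from tin and reductive elimination follows, while the hindered ketone stays inert.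

Step 3
Reactants: 4 2,2-dimethyl-3-vinylcyclohex-3-en-1-one; 5 (E)-2-methylbut-2-enal (tiglaldehyde)
Product: 6 (1S,2R,8aR)-1,2,5,5-tetramethyl-6-oxo-1,2,3,5,6,7,8,8a-octahydronaphthalene-1-carbaldehyde (8R,9S,10R; both methyls on C8/C9 cis, CHO trans to the C8 methyl)
Conditions: enantiopure IDPi (imidodiphosphorimidate from two identical 3,3'-bis[3,5-bis(trifluoromethyl)phenyl]-BINOL units, N-triflyl groups; 5 mol %; whichever series gives the 8R,9S adduct), 5 (3 equiv), toluene, −40 °C
Reagents that add atoms: none
Why: Proposed new method: an enantioselective Diels–Alder reaction in which a confined, strongly acidic chiral imidodiphosphorimidate (not yet applied to all-carbon [4+2] reactions of alpha,beta-disubstituted enals with unactivated semicyclic dienes) protonates or hydrogen-bonds the s-trans enal 5, so that the LUMO-lowered C-beta is attacked first by the terminal CH2 of the diene (largest HOMO coefficient; the gem-dimethyl group holds 4 s-cis) and the asynchronous concerted C9–C10 closure follows ("ortho" regiochemistry); the chiral anion pocket covers the C-alpha-Si face so both bonds form on the C-alpha-Re/C-beta-Si face (8R,9S), the E geometry of 5 is transferred suprafacially into the cis relation of the two methyls, and because C10 is erased in step 6 only dienophile-face selectivity is needed (not endo/exo or diene-face selectivity); the closest known reaction types are the cationic-oxazaborolidine-catalysed Diels–Alder reaction of 2-substituted enals and the IDPi/silylium-catalysed Diels–Alder reaction of alpha,beta-unsaturated esters.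

Step 4
Reactants: 6 (1S,2R,8aR)-1,2,5,5-tetramethyl-6-oxo-1,2,3,5,6,7,8,8a-octahydronaphthalene-1-carbaldehyde
Product: 7 (4aS,5S,6R)-5-ethenyl-1,1,5,6-tetramethyl-3,4,4a,5,6,7-hexahydronaphthalen-2(1H)-one
Conditions: MePPh3Br (1.15 equiv), KOtBu (1.1 equiv), THF, 0 °C; then 6, −20 → 0 °C
Reagents that add atoms: methyltriphenylphosphonium bromide, C[P+](c1ccccc1)(c1ccccc1)c1ccccc1.[Br-]
Why: Wittig methylenation: with about one equivalent of ylide at low temperature the non-enolisable aldehyde reacts far faster than the alpha-quaternary, enolisable C3 ketone, and no stereocentre is touched.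

Step 5
Reactants: 7 (4aS,5S,6R)-5-ethenyl-1,1,5,6-tetramethyl-3,4,4a,5,6,7-hexahydronaphthalen-2(1H)-one; 8 4-bromofuran-2(5H)-one
Product: 10 4-{2-[(1S,2R,8aS)-1,2,5,5-tetramethyl-6-oxo-1,2,3,5,6,7,8,8a-octahydronaphthalen-1-yl]ethyl}furan-2(5H)-one, via B-alkyl-9-BBN adduct 9 (not isolated)
Conditions: 9-BBN (1.2 equiv), THF, 0 → 23 °C; then 8 (1.3 equiv), PdCl2(dppf) (5 mol %), AsPh3 (10 mol %), aq K3PO4, DMF, 23 → 40 °C
Reagents that add atoms: none
Why: Anti-Markovnikov hydroboration of the only monosubstituted alkene (the trisubstituted ring alkene and the neopentyl C3 ketone react much more slowly with 9-BBN), followed by B-alkyl Suzuki–Miyaura coupling, in which zerovalent palladium inserts into the C–Br bond and forms C12–C13 without touching a stereocentre.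

Step 6
Reactants: 10 4-{2-[(1S,2R,8aS)-1,2,5,5-tetramethyl-6-oxo-1,2,3,5,6,7,8,8a-octahydronaphthalen-1-yl]ethyl}furan-2(5H)-one
Product: 11 4-{2-[(1S,2R)-1,2,5,5-tetramethyl-6-oxo-1,2,3,4,5,6,7,8-octahydronaphthalen-1-yl]ethyl}furan-2(5H)-one ((8R,9S)-3-oxohalima-5(10),13-dien-15,16-olide)
Conditions: p-TsOH·H2O (0.3 equiv), benzene, 80 °C
Reagents that add atoms: none
Why: Acid-catalysed alkene isomerisation under thermodynamic control: protonation at C6 gives the tertiary C5 cation and loss of H-10 gives the tetrasubstituted C5=C10 alkene, both C10 epimers converge, the C3 ketone disfavours a 1,2-methyl shift from C4 (it would give an alpha-acyl cation), and C8/C9 are untouched.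

Step 7
Reactants: 11 4-{2-[(1S,2R)-1,2,5,5-tetramethyl-6-oxo-1,2,3,4,5,6,7,8-octahydronaphthalen-1-yl]ethyl}furan-2(5H)-one
Product: 12 4-{2-[(1S,2R,6R)-6-hydroxy-1,2,5,5-tetramethyl-1,2,3,4,5,6,7,8-octahydronaphthalen-1-yl]ethyl}furan-2(5H)-one (3R,8R,9S)
Conditions: (S)-2-methyl-CBS-oxazaborolidine (20 mol %), BH3·SMe2, THF, −20 °C; MeOH quench
Reagents that add atoms: none
Why: Corey–Bakshi–Shibata reduction: hydride delivery is catalyst-controlled with quaternary C4 as the large and C2H2 as the small substituent, so the (S)-catalyst gives the 3R alcohol, the remote C8/C9 centres exert no bias, and the butenolide and the tetrasubstituted alkene are inert.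

Step 8
Reactants: 12 4-{2-[(1S,2R,6R)-6-hydroxy-1,2,5,5-tetramethyl-1,2,3,4,5,6,7,8-octahydronaphthalen-1-yl]ethyl}furan-2(5H)-one
Product: 14 (2S,3R,8R)-8-hydroxy-2,3,7,7-tetramethyl-2-[2-(5-oxo-2,5-dihydrofuran-3-yl)ethyl]cyclodecane-1,6-dione, via secondary ozonide 13 (not isolated)
Conditions: O3, CH2Cl2, −78 °C (Sudan Red 7B end point); PPh3 (1.2 equiv), −78 → 23 °C
Reagents that add atoms: ozone, [O-][O+]=O
Why: Ozonolysis (Criegee mechanism): the electron-rich tetrasubstituted alkene reacts orders of magnitude faster than the electron-poor butenolide alkene, the dye marks the end point, PPh3 reduces the ozonide, both six-membered rings open to the ten-membered 1,6-dione, and no stereocentre changes.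

Step 9
Reactants: 14 (2S,3R,8R)-8-hydroxy-2,3,7,7-tetramethyl-2-[2-(5-oxo-2,5-dihydrofuran-3-yl)ethyl]cyclodecane-1,6-dione
Product: 15 (2R,3aS,5S,6R,8aS)-2,8a-dihydroxy-1,1,5,6-tetramethyl-5-[2-(5-oxo-2,5-dihydrofuran-3-yl)ethyl]octahydroazulen-4(1H)-one (target)
Conditions: DBU (0.2 equiv), toluene, 23 °C
Reagents that add atoms: none
Why: Transannular aldol addition under reversible amine-base catalysis: only C1 and C6 carry alpha-hydrogens, the C5 carbonyl is activated by a six-membered hydrogen bond from the C3–OH, so the C10 enolate carbon C1 closes onto C5; that hydrogen bond places the new C5–OH cis to the C3–OH, and the epimerisable C1 settles in the trans-fused ketol (O3–H···O5–H···O=C10 hydrogen-bond chain), while the competing C6-to-C10 closure and wrong epimers revert by retro-aldol.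

## Compound list

1 | 2,2-dimethylcyclohexane-1,3-dione | CC1(C)C(=O)CCCC1=O | starting material
2 | lithium 6,6-dimethyl-5-oxocyclohex-1-en-1-olate | [Li+].[O-]C1=CCCC(=O)C1(C)C | intermediate
3 | 6,6-dimethyl-5-oxocyclohex-1-en-1-yl trifluoromethanesulfonate | CC1(C)C(=O)CCC=C1OS(=O)(=O)C(F)(F)F | intermediate
4 | 2,2-dimethyl-3-vinylcyclohex-3-en-1-one | C=CC1=CCCC(=O)C1(C)C | intermediate
5 | (E)-2-methylbut-2-enal | C/C=C(\C)C=O | starting material
6 | (1S,2R,8aR)-1,2,5,5-tetramethyl-6-oxo-1,2,3,5,6,7,8,8a-octahydronaphthalene-1-carbaldehyde | C[C@@H]1CC=C2[C@@H](CCC(=O)C2(C)C)[C@@]1(C)C=O | intermediate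
7 | (4aS,5S,6R)-5-ethenyl-1,1,5,6-tetramethyl-3,4,4a,5,6,7-hexahydronaphthalen-2(1H)-one | C[C@@H]1CC=C2[C@@H](CCC(=O)C2(C)C)[C@@]1(C)C=C | intermediate
8 | 4-bromofuran-2(5H)-one | O=C1C=C(Br)CO1 | starting material
9 | B-alkyl-9-BBN adduct of 7 (boron on C12) | C[C@@H]1CC=C2[C@@H](CCC(=O)C2(C)C)[C@@]1(C)CCB1C2CCCC1CCC2 | intermediate
10 | 4-{2-[(1S,2R,8aS)-1,2,5,5-tetramethyl-6-oxo-1,2,3,5,6,7,8,8a-octahydronaphthalen-1-yl]ethyl}furan-2(5H)-one | C[C@@H]1CC=C2[C@@H](CCC(=O)C2(C)C)[C@@]1(C)CCC1=CC(=O)OC1 | intermediate
11 | 4-{2-[(1S,2R)-1,2,5,5-tetramethyl-6-oxo-1,2,3,4,5,6,7,8-octahydronaphthalen-1-yl]ethyl}furan-2(5H)-one | C[C@@H]1CCC2=C(CCC(=O)C2(C)C)[C@@]1(C)CCC1=CC(=O)OC1 | intermediate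
12 | 4-{2-[(1S,2R,6R)-6-hydroxy-1,2,5,5-tetramethyl-1,2,3,4,5,6,7,8-octahydronaphthalen-1-yl]ethyl}furan-2(5H)-one | C[C@@H]1CCC2=C(CC[C@@H](O)C2(C)C)[C@@]1(C)CCC1=CC(=O)OC1 | intermediate
13 | secondary ozonide of 12 (1,2,4-trioxolane across C5/C10; face not defined) | C[C@@H]1CCC23OOC(O2)(CC[C@@H](O)C3(C)C)[C@@]1(C)CCC1=CC(=O)OC1 | intermediate
14 | (2S,3R,8R)-8-hydroxy-2,3,7,7-tetramethyl-2-[2-(5-oxo-2,5-dihydrofuran-3-yl)ethyl]cyclodecane-1,6-dione | C[C@@H]1CCC(=O)C(C)(C)[C@H](O)CCC(=O)[C@@]1(C)CCC1=CC(=O)OC1 | intermediate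
15 | (2R,3aS,5S,6R,8aS)-2,8a-dihydroxy-1,1,5,6-tetramethyl-5-[2-(5-oxo-2,5-dihydrofuran-3-yl)ethyl]octahydroazulen-4(1H)-one | C[C@@H]1CC[C@]2(O)[C@H](C[C@@H](O)C2(C)C)C(=O)[C@@]1(C)CCC1=CC(=O)OC1 | target

## Step count and weak points

Total step count: 9. Longest linear sequence: 9 (1 to 15; 5 and 8 are bought).

**Step 3 (the proposed new step).** Tiglaldehyde is a poor dienophile, diene 4 may oligomerise under a strong acid, and the enantioselectivity is unproven.

- The fallback sets out from 4 and 5 and comes back at 6.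
- It gives up Brønsted-acid ion pairing for a covalently bound chiral boron Lewis acid, which is known chemistry for 2-substituted enals.
- The catalyst is the oxazaborolidine from (S)-diphenylprolinol and o-tolylboroxine, activated with Tf2NH (20 mol %, CH2Cl2, −78 → −40 °C).
- The aldehyde oxygen binds to boron on the convex face. A formyl C–H···O contact to the ring oxygen fixes the s-trans enal next to one phenyl group, which blocks the C-alpha-Si face. The diene therefore adds to the C-alpha-Re face as required.
- No new compound is made (F0).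

**Step 6.** The C5 cation is slowed by the C3 carbonyl. The equilibrium may also stop at a mixture of alkene isomers, or cationic skeletal shifts may set in on long heating.

- The fallback sets out from 10 and comes back at 11.
- It replaces equilibration by a stepwise addition–elimination.
- Dry HCl in CH2Cl2 at −30 °C adds across C5=C6 to give the tertiary 5-chloride F1 (trans-decalin, Cl anti to H-10).
- E2 elimination with LiBr/Li2CO3 in DMF at 100 °C removes the antiperiplanar H-10 (Zaitsev). Recovered 10 is recycled.

**Step 9.** The closure may go the other way (C6 onto C10). The ketol may also lose water, or the a5/a6 diastereomer ratio may be poor.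

- The fallback sets out from 11 and comes back at 15.
- It changes the order of events so that the acceptor carbonyl is biased electronically.
- Ozonolysis of the ketone 11 (O3, then PPh3) goes through the secondary ozonide F2 to the triketone F3.
- In F3, C5 belongs to a non-enolisable 2,2-dimethyl-1,3-dione and is the most electrophilic carbonyl.
- Base-mediated transannular aldol addition (DBU, toluene) then gives the ketol dione F4.
- A final (S)-CBS/BH3·SMe2 reduction converts the cyclopentanone carbonyl C3 to the 3R alcohol. This carbonyl has quaternary C4 as its large group. The C10 ketone, flanked by quaternary C9 and tertiary C1, stays untouched.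

## Further compounds

F0 | step 3 | none | none
F1 | step 6 | 5-chloro adduct of 10 (trans-decalin, Cl anti to H-10) | C[C@@H]1CC[C@@]2(Cl)[C@@H](CCC(=O)C2(C)C)[C@@]1(C)CCC1=CC(=O)OC1
F2 | step 9 | secondary ozonide of 11 (face not defined) | C[C@@H]1CCC23OOC(O2)(CCC(=O)C3(C)C)[C@@]1(C)CCC1=CC(=O)OC1
F3 | step 9 | (7S,8R)-2,2,7,8-tetramethyl-7-[2-(5-oxo-2,5-dihydrofuran-3-yl)ethyl]cyclodecane-1,3,6-trione | C[C@@H]1CCC(=O)C(C)(C)C(=O)CCC(=O)[C@@]1(C)CCC1=CC(=O)OC1
F4 | step 9 | 3-oxo analogue of 15 (8a-hydroxy-1,1,5,6-tetramethyl-5-[2-(5-oxo-2,5-dihydrofuran-3-yl)ethyl]hexahydroazulene-2,4-dione, ring fusion as in 15) | C[C@@H]1CC[C@]2(O)[C@H](CC(=O)C2(C)C)C(=O)[C@@]1(C)CCC1=CC(=O)OC1
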